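The theta run levelled off near 36.3 % of its substrate on 0.37 equiv of reagent, so we take each target to cost one reagent, and reagent as the limiting reagent in a flask charged with less than one equivalent of it.

| flask | substrate | reagent | free catalyst | remark | time |
|---|---|---|---|---|---|
| theta | 0.050 M | 0.37 equiv | 0.79 mol% | run made earlier |  |
| zeta | 0.050 M | 0.95 equiv | 0.79 mol% | run made earlier |  |
| delta | 0.050 M | 2.1 equiv | 0.79 mol% | run made earlier |  |
| epsilon | 0.050 M | 0.50 equiv | 0.3 mol% | run made earlier |  |
| Thursday's | 0.050 M | 0.500 equiv | 0.79 mol% |  | 8.0 d |
| Sunday's | 0.050 M | 2.00 equiv | 0.5 mol% |  | 8.0 d |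
| Saturday's | 0.025 M | 1.50 equiv | 0.79 mol% |  | 8.0 d |
| Wednesday's | 0.025 M | 0.500 equiv | 0.2 mol% |  | 8.0 d |

- theta (time / d: target / %): 1.67: 35.4; 3.00: 37.0; 5.00: 36.6; 6.00: 37.0; 8.00: 36.3
- zeta (time / d: target / %): 0.625: 44.6; 1.25: 62.7; 2.50: 78.6; 4.00: 85.9; 8.00: 91.6
- delta (time / d: target / %): 0.625: 53.0; 2.08: 92.7; 4.00: 99.8; 6.00: 99.3; 8.00: 99.9
- epsilon (time / d: target / %): 1.67: 31.7; 3.00: 41.2; 5.00: 45.4; 6.00: 47.1; 8.00: 48.3

(scatter of a reading: 0.5 percentage points)

- the analysis behind the earlier runs scatters by 0.5 percentage points, standard deviation

- the flasks put in order of amount of target, in percent of the substrate charged, best first, at 8.0 d (Thursday's / Sunday's / Saturday's / Wednesday's)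
- the amount of target, in percent of the substrate charged of the flask you put first, at 8.0 d
- the amount of target, in percent of the substrate charged of the flask you put last, at 8.0 d

We turn the settings one at a time. Reagent first: 0.500 equiv puts a ceiling on Thursday's and Wednesday's at that share of the substrate, while Sunday's and Saturday's have reagent in excess.

Catalyst next. We assume that substrate loses a fraction set by catalyst concentration times time, and we compare flasks by the matched time: the time at which an earlier run with similar equivalents of reagent had the same catalyst concentration times time as the new flask. The epsilon run at 1.67 d and the delta run at 0.625 d nearly match in this product, and between these two readings the reagent charge differs by a factor of 4.20, more than the factor of 1.67 in target.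

Substrate last: no run diluted it. We therefore wager that dilution acts through catalyst concentration, and we neglect the halved reagent concentration.

For Wednesday's, the matched time on epsilon is 2.67 d. Interpolating epsilon's readings gives 38.8 %. Thursday's matches epsilon at 21.1 d, past its last reading of 48.3 %. Sunday's matches delta at 5.06 d, where delta's readings are near 99.3 %.

The forecast gives Sunday's > Saturday's > Thursday's > Wednesday's, with top 99.7 % (98.8 % to 100 %) and low 31 % (26 % to 41 %). Its low is under our 38.8 %, on the grounds “Assuming mass action, with catalyst, substrate and reagent all diluted, fractional rate falls about fourfold and inhibition eases.”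

The simulation gives Sunday's > Saturday's > Thursday's > Wednesday's, with top 99.8 % and low 38.2 %.

    substrate + free catalyst ⇌ catalyst intermediate A (K = 21.0 M⁻¹, k = 4.80 M⁻¹ min⁻¹)
    reagent + catalyst intermediate A ⇌ catalyst intermediate B (K = 32.0 M⁻¹, k = 29.0 M⁻¹ min⁻¹)
    catalyst intermediate B ⇌ by-product + catalyst intermediate C (K = 0.0270 M, k = 2.20 min⁻¹)
    catalyst intermediate C → free catalyst + target (k = 0.360 min⁻¹)
    substrate + catalyst intermediate A → spent catalyst (k = 0.00760 M⁻¹ min⁻¹)

Wednesday's reached 38.2 %, against 38.8 % read at the matched time of 2.67 d and 7.2 percentage points above the forecast. In Wednesday's, half of the turnover of substrate with free catalyst up to the asked time was done by 2.15 d, and at 8.00 d substrate stood at 61.6 %, reagent at 23.5 % of its charge and spent catalyst at 27.9 % of the catalyst charged.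

Now take Wednesday's flask with 2.00 equiv of reagent. Its matched time on delta is 1.01 d, and delta's first reading, read as pseudo-first-order loss of substrate at 1.21 d⁻¹, gives 70.5 %. The simulated flask gives 74.3 %.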